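**Strategy.** The bicyclic core (benzofuran numbering: O1, C2, C3, C3a, C4–C7, C7a) is opened across the cyclohexane ring at C4–C5 and C3a–C7a. The C3=C3a alkene, endocyclic to the dihydrofuran, exocyclic to the cyclohexane and flanked by the quaternary carbons C4 and C7a, is the trace of a 1,1-dimethylallene whose distal π bond has served as dienophile. An acyclic (R)-α-allenyl dienyl ether therefore folds, in one intramolecular Diels–Alder reaction, into both rings, forming both C–C bonds and the quaternary C7a. The C6 carbinol follows by equatorial hydride delivery; two Horner–Wadsworth–Emmons couplings on commercial 2,7-dimethylocta-2,4,6-trienedial complete the polyene.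

Key step: step 5

Remark: the tetrahydropyranyl ether 2 is taken as a purchasable reagent (mixture of acetal epimers), and every operation after the cycloaddition avoids strong acid because the C2–O1 bond is doubly allylic.

**Step 1**
Reactants: 1 ethyl (2E)-3-methyl-4-oxobut-2-enoate; 2 2-[(2-methylbut-3-yn-2-yl)oxy]oxane
Product: 3 ethyl (2E,4S)-4-hydroxy-3,7-dimethyl-7-(oxan-2-yloxy)oct-2-en-5-ynoate
Conditions: ZnMe2 (3 equiv), (R,R)-ProPhenol (20 mol %), Ph3P=O (40 mol %), PhMe, 0 °C
Reagents that add atoms: none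
Why: Zinc–ProPhenol-catalysed asymmetric alkynylation of an α-branched enal: the zinc alkynylide adds 1,2 to the aldehyde and spares the ester, and the ligand enantiomer is the one that delivers the alkynyl group to the Re face, which sets the (4S)-carbinol, the later C2 of the dihydrofuran.

**Step 2**
Reactants: 3 ethyl (2E,4S)-4-hydroxy-3,7-dimethyl-7-(oxan-2-yloxy)oct-2-en-5-ynoate
Product: 4 (2E,4R)-3,7-dimethylocta-2,5,6-triene-1,4-diol
Conditions: LiAlH4, Et2O, 0 °C, then reflux
Reagents that add atoms: none
Why: LiAlH4 reduces the enoate to the allylic alcohol and, from the propargylic alkoxyaluminate, adds hydride trans across the alkyne and expels the tertiary tetrahydropyranyloxy group (net SN2' hydride substitution), which unveils the 1,1-dimethylallene without touching the carbinol centre (the descriptor changes from S to R only because the alkyne has become an allene).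

**Step 3**
Reactants: 4 (2E,4R)-3,7-dimethylocta-2,5,6-triene-1,4-diol
Product: 5 (2E,4R)-3,7-dimethyl-1-[(triethylsilyl)oxy]octa-2,5,6-trien-4-ol
Conditions: Et3SiCl (1 equiv), imidazole, CH2Cl2, −78 °C
Reagents that add atoms: chlorotriethylsilane CC[Si](Cl)(CC)CC
Why: Silylation at low temperature selects the unhindered primary allylic hydroxyl over the secondary one, which is needed free for the next step.

**Step 4**
Reactants: 5 (2E,4R)-3,7-dimethyl-1-[(triethylsilyl)oxy]octa-2,5,6-trien-4-ol; 6 pent-3-yn-2-one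
Product: 7 (3E)-4-({(2E,4R)-3,7-dimethyl-1-[(triethylsilyl)oxy]octa-2,5,6-trien-4-yl}oxy)pent-3-en-2-one
Conditions: NaH (10 mol %), THF, 0 → 23 °C
Reagents that add atoms: none
Why: Base-catalysed oxa-Michael addition of the secondary alkoxide to the ynone gives the β-alkoxy enone, which equilibrates through reversible addition to the (E)-isomer with the ether oxygen trans to the acetyl group, the geometry that later places the tether on the outside of the diene.

**Step 5**
Reactants: 7 (3E)-4-({(2E,4R)-3,7-dimethyl-1-[(triethylsilyl)oxy]octa-2,5,6-trien-4-yl}oxy)pent-3-en-2-one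
Product: 9 (2R,7aR)-4,4,7a-trimethyl-6-[(triethylsilyl)oxy]-2-{(2E)-4-[(triethylsilyl)oxy]but-2-en-2-yl}-2,4,5,7a-tetrahydro-1-benzofuran, via siloxydiene 8 (not isolated)
Conditions: LiN(i-Pr)2, Et3SiCl, THF, −78 °C; then PhMe, Et3N (cat.), 90 °C
Reagents that add atoms: chlorotriethylsilane CC[Si](Cl)(CC)CC
Why: Kinetic α′-deprotonation and O-silylation give the (E)-1-alkoxy-3-siloxydiene 8, whose s-cis conformer adds in a concerted, asynchronous [4+2] cycloaddition across the distal C3a=C4 π bond of the 1,1-dimethylallene, a bond that lies in the plane of the tether and points at both diene termini (C5 to C4, C7a to C3a). The closest known reaction type is the intramolecular Diels–Alder reaction of an allene through its distal double bond over a two-atom link, as in Himbert-type arene–allene and allenyl ether cycloadditions. The cyclohexene closes by the cycloaddition itself and the 2,5-dihydrofuran as the tether ring of a type 1 intramolecular Diels–Alder reaction (link O1–C2–C3, with the surviving allene bond C3=C3a endocyclic). C7a is the only new stereocentre and is set relative to the (R)-carbinol C2: the flat tether allows just two transition states, with the C2 side chain either on the face of the inside methyl or on that of the diene C7–H, and the latter should be preferred and gives the 2,7a-trans (7aR) adduct, although the bias is expected to be modest because C2 sits 1,3 across the ring oxygen. The step needs site selectivity for the distal allene bond and periselectivity over [3,3] shifts of the allyl vinyl ether: attack on the proximal bond would require an oxetane, the (E)-enol ether holds the tether on the outside of the diene, and the strain of the allene should let the cycloaddition run below the temperature of the Claisen pathway. Any 7a-epimer is removed by chromatography at diol 11.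

**Step 6**
Reactants: 9 (2R,7aR)-4,4,7a-trimethyl-6-[(triethylsilyl)oxy]-2-{(2E)-4-[(triethylsilyl)oxy]but-2-en-2-yl}-2,4,5,7a-tetrahydro-1-benzofuran
Product: 11 (2R,6S,7aR)-2-[(2E)-4-hydroxybut-2-en-2-yl]-4,4,7a-trimethyl-2,4,5,6,7,7a-hexahydro-1-benzofuran-6-ol, via ketone 10 (not isolated)
Conditions: Bu4NF, AcOH, THF, 0 °C; then CeCl3·7H2O, NaBH4, MeOH, −78 °C
Reagents that add atoms: none
Why: Buffered fluoride cleaves the enol silyl ether and the primary silyl ether without building up enolate (which would expel the ring oxygen by β-elimination), and under Luche conditions hydride then enters the cyclohexanone equatorially, anti to the two syn-axial methyl groups on C4 and C7a, to give the axial (6S)-alcohol cis to the 7a-methyl.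

**Step 7**
Reactants: 11 (2R,6S,7aR)-2-[(2E)-4-hydroxybut-2-en-2-yl]-4,4,7a-trimethyl-2,4,5,6,7,7a-hexahydro-1-benzofuran-6-ol
Product: 12 (2E)-3-[(2R,6S,7aR)-6-hydroxy-4,4,7a-trimethyl-2,4,5,6,7,7a-hexahydro-1-benzofuran-2-yl]but-2-enal
Conditions: MnO2, CH2Cl2, 23 °C
Reagents that add atoms: none
Why: MnO2 oxidises only the primary allylic alcohol to the (E)-enal and leaves the secondary, non-allylic C6 hydroxyl and the acid-labile C2–O1 bond untouched.

**Step 8**
Reactants: 13 (2E,4E,6E)-2,7-dimethylocta-2,4,6-trienedial; 14 triethyl phosphonoacetate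
Product: 15 ethyl (2E,4E,6E,8E)-4,9-dimethyl-10-oxodeca-2,4,6,8-tetraenoate
Conditions: NaH, THF, 0 °C (13 in threefold excess)
Reagents that add atoms: none
Why: Horner–Wadsworth–Emmons mono-olefination of the symmetric dialdehyde, used in excess to suppress double reaction, gives the (E)-enoate.

**Step 9**
Reactants: 15 ethyl (2E,4E,6E,8E)-4,9-dimethyl-10-oxodeca-2,4,6,8-tetraenoate
Product: 16 ethyl (2E,4E,6E,8E)-10-hydroxy-4,9-dimethyldeca-2,4,6,8-tetraenoate
Conditions: NaBH4, EtOH, 0 °C
Reagents that add atoms: none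
Why: NaBH4 reduces the conjugated aldehyde 1,2 and is too mild to touch the dienoate ester.

**Step 10**
Reactants: 16 ethyl (2E,4E,6E,8E)-10-hydroxy-4,9-dimethyldeca-2,4,6,8-tetraenoate
Product: 17 ethyl (2E,4E,6E,8E)-10-bromo-4,9-dimethyldeca-2,4,6,8-tetraenoate
Conditions: PBr3, pyridine (cat.), Et2O, −10 °C
Reagents that add atoms: phosphorus tribromide BrP(Br)Br
Why: PBr3 converts the primary allylic alcohol into the bromide by SN2 substitution, the conjugated primary bromide being also the thermodynamic allylic isomer.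

**Step 11**
Reactants: 17 ethyl (2E,4E,6E,8E)-10-bromo-4,9-dimethyldeca-2,4,6,8-tetraenoate
Product: 18 ethyl (2E,4E,6E,8E)-10-(diethoxyphosphoryl)-4,9-dimethyldeca-2,4,6,8-tetraenoate
Conditions: P(OEt)3, PhMe, 90 °C
Reagents that add atoms: triethyl phosphite CCOP(OCC)OCC
Why: Michaelis–Arbuzov reaction of the primary allylic bromide with triethyl phosphite.

**Step 12**
Reactants: 12 (2E)-3-[(2R,6S,7aR)-6-hydroxy-4,4,7a-trimethyl-2,4,5,6,7,7a-hexahydro-1-benzofuran-2-yl]but-2-enal; 18 ethyl (2E,4E,6E,8E)-10-(diethoxyphosphoryl)-4,9-dimethyldeca-2,4,6,8-tetraenoate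
Product: 19 ethyl (2E,4E,6E,8E,10E,12E)-13-[(2R,6S,7aR)-6-hydroxy-4,4,7a-trimethyl-2,4,5,6,7,7a-hexahydro-1-benzofuran-2-yl]-4,9-dimethyltetradeca-2,4,6,8,10,12-hexaenoate
Conditions: NaN(SiMe3)2, THF, −78 °C; then enal 12, −78 → 0 °C
Reagents that add atoms: none
Why: Horner–Wadsworth–Emmons olefination: the ester-stabilised polyenyl phosphonate anion reacts through the carbon bearing phosphorus with the enal to form the new disubstituted alkene with E geometry, and it is not basic enough to deprotonate the free C6 hydroxyl or the C2–H of the dihydrofuran.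

**Step 13**
Reactants: 19 ethyl (2E,4E,6E,8E,10E,12E)-13-[(2R,6S,7aR)-6-hydroxy-4,4,7a-trimethyl-2,4,5,6,7,7a-hexahydro-1-benzofuran-2-yl]-4,9-dimethyltetradeca-2,4,6,8,10,12-hexaenoate
Product: 20 (2E,4E,6E,8E,10E,12E)-13-[(2R,6S,7aR)-6-hydroxy-4,4,7a-trimethyl-2,4,5,6,7,7a-hexahydro-1-benzofuran-2-yl]-4,9-dimethyltetradeca-2,4,6,8,10,12-hexaen-1-ol
Conditions: i-Bu2AlH, CH2Cl2, −78 °C; sodium potassium tartrate work-up
Reagents that add atoms: none
Why: i-Bu2AlH reduces the conjugated ester 1,2 to the primary allylic alcohol at low temperature, and the non-acidic tartrate work-up preserves the configuration at C2 of the dihydrofuran.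

**Compound list**

1 | ethyl (2E)-3-methyl-4-oxobut-2-enoate | CCOC(=O)/C=C(\C)C=O | starting material
2 | 2-[(2-methylbut-3-yn-2-yl)oxy]oxane (mixture of acetal epimers) | C#CC(C)(C)OC1CCCCO1 | starting material
3 | ethyl (2E,4S)-4-hydroxy-3,7-dimethyl-7-(oxan-2-yloxy)oct-2-en-5-ynoate | CCOC(=O)/C=C(\C)[C@H](O)C#CC(C)(C)OC1CCCCO1 | intermediate
4 | (2E,4R)-3,7-dimethylocta-2,5,6-triene-1,4-diol | OC/C=C(\C)[C@H](O)C=C=C(C)C | intermediate
5 | (2E,4R)-3,7-dimethyl-1-[(triethylsilyl)oxy]octa-2,5,6-trien-4-ol | CC[Si](CC)(CC)OC/C=C(\C)[C@H](O)C=C=C(C)C | intermediate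
6 | pent-3-yn-2-one | CC#CC(C)=O | starting material
7 | (3E)-4-({(2E,4R)-3,7-dimethyl-1-[(triethylsilyl)oxy]octa-2,5,6-trien-4-yl}oxy)pent-3-en-2-one | CC(=O)/C=C(\C)O[C@H](C=C=C(C)C)/C(C)=C/CO[Si](CC)(CC)CC | intermediate
8 | triethyl{[(3E)-4-({(2E,4R)-3,7-dimethyl-1-[(triethylsilyl)oxy]octa-2,5,6-trien-4-yl}oxy)penta-1,3-dien-2-yl]oxy}silane | C=C(O[Si](CC)(CC)CC)/C=C(\C)O[C@H](C=C=C(C)C)/C(C)=C/CO[Si](CC)(CC)CC | intermediate
9 | (2R,7aR)-4,4,7a-trimethyl-6-[(triethylsilyl)oxy]-2-{(2E)-4-[(triethylsilyl)oxy]but-2-en-2-yl}-2,4,5,7a-tetrahydro-1-benzofuran | CC[Si](CC)(CC)OC/C=C(\C)[C@H]1C=C2C(C)(C)CC(O[Si](CC)(CC)CC)=C[C@@]2(C)O1 | intermediate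
10 | (2R,7aR)-2-[(2E)-4-hydroxybut-2-en-2-yl]-4,4,7a-trimethyl-2,4,5,7a-tetrahydro-1-benzofuran-6(7H)-one | OC/C=C(\C)[C@H]1C=C2C(C)(C)CC(=O)C[C@@]2(C)O1 | intermediate
11 | (2R,6S,7aR)-2-[(2E)-4-hydroxybut-2-en-2-yl]-4,4,7a-trimethyl-2,4,5,6,7,7a-hexahydro-1-benzofuran-6-ol | OC/C=C(\C)[C@H]1C=C2C(C)(C)C[C@H](O)C[C@@]2(C)O1 | intermediate
12 | (2E)-3-[(2R,6S,7aR)-6-hydroxy-4,4,7a-trimethyl-2,4,5,6,7,7a-hexahydro-1-benzofuran-2-yl]but-2-enal | O=C/C=C(\C)[C@H]1C=C2C(C)(C)C[C@H](O)C[C@@]2(C)O1 | intermediate
13 | (2E,4E,6E)-2,7-dimethylocta-2,4,6-trienedial | O=C/C(C)=C/C=C/C=C(C)/C=O | starting material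
14 | triethyl phosphonoacetate | CCOC(=O)CP(=O)(OCC)OCC | starting material
15 | ethyl (2E,4E,6E,8E)-4,9-dimethyl-10-oxodeca-2,4,6,8-tetraenoate | CCOC(=O)/C=C/C(C)=C/C=C/C=C(C)/C=O | intermediate
16 | ethyl (2E,4E,6E,8E)-10-hydroxy-4,9-dimethyldeca-2,4,6,8-tetraenoate | CCOC(=O)/C=C/C(C)=C/C=C/C=C(C)/CO | intermediate
17 | ethyl (2E,4E,6E,8E)-10-bromo-4,9-dimethyldeca-2,4,6,8-tetraenoate | CCOC(=O)/C=C/C(C)=C/C=C/C=C(C)/CBr | intermediate
18 | ethyl (2E,4E,6E,8E)-10-(diethoxyphosphoryl)-4,9-dimethyldeca-2,4,6,8-tetraenoate | CCOC(=O)/C=C/C(C)=C/C=C/C=C(C)/CP(=O)(OCC)OCC | intermediate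
19 | ethyl (2E,4E,6E,8E,10E,12E)-13-[(2R,6S,7aR)-6-hydroxy-4,4,7a-trimethyl-2,4,5,6,7,7a-hexahydro-1-benzofuran-2-yl]-4,9-dimethyltetradeca-2,4,6,8,10,12-hexaenoate | CC(/C=C/C=C(\C)[C@H]1C=C2C(C)(C)C[C@H](O)C[C@@]2(C)O1)=C\C=C\C=C(C)\C=C\C(=O)OCC | intermediate
20 | (2E,4E,6E,8E,10E,12E)-13-[(2R,6S,7aR)-6-hydroxy-4,4,7a-trimethyl-2,4,5,6,7,7a-hexahydro-1-benzofuran-2-yl]-4,9-dimethyltetradeca-2,4,6,8,10,12-hexaen-1-ol (CNP0263491.1) | CC(/C=C/C=C(\C)[C@H]1C=C2C(C)(C)C[C@H](O)C[C@@]2(C)O1)=C\C=C\C=C(C)\C=C\CO | target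

**Totals.** Total step count: 13. Longest linear sequence: 9 steps (steps 1–7, 12 and 13).

**Steps most likely to fail**

Step 5. The two faces of the diene terminus C7a are discriminated only weakly, because the controlling centre C2 lies 1,3 across the ring oxygen and meets an inside methyl on one face and the diene C7–H on the other. A [3,3] shift of the allyl vinyl ether can also compete, so 9 may form as a near-equal mixture of 7a-epimers. In the fallback C7a is erased and then re-set by reagent and ring control instead of by the cycloaddition. Setting out from 9 (any epimer ratio), Bu4NF followed by DBU in THF removes both silyl groups and opens the β-alkoxy ketone of either epimer by β-elimination to one compound, the ring-opened hydroxy dienone F1. Corey–Bakshi–Shibata reduction ((R)-2-methyl-CBS-oxazaborolidine, BH3·SMe2) sets the ring carbinol under reagent control and gives the (1S)-dienol F2. Hydroxyl-directed oxymercuration with Hg(OCOCF3)2 should place mercury on C7 syn to the allylic hydroxyl and let the C2 hydroxyl close the dihydrofuran anti to it at C7a, giving the organomercurial F3 (not isolated). Demercuration with NaBH4/NaOH comes back to the route at 11.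

Step 6. Ketone 10 may lose the ring oxygen by β-elimination (retro-oxa-Michael reaction to the conjugated dienone) during desilylation, before hydride is delivered. In the fallback the C7a–O1 bond is made after the ketone is unmasked instead of being carried through it. Setting out from 9, the elimination is driven to completion (Bu4NF, then DBU) to the hydroxy dienone described as F1 in the preceding fallback. F1 is re-closed to 10 by a 5-exo oxa-Michael addition under a bifunctional cinchona squaramide catalyst at low temperature, which also chooses the face of C7a. Reduction in the same flask with NaBH4/CeCl3·7H2O rejoins the route at 11. No further compound arises.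

Step 4. Conjugate addition of the hindered secondary alkoxide to the internal ynone may be slow, with base-induced oligomerisation of 6 and incomplete Z-to-E equilibration. The fallback replaces addition to an alkyne by addition–elimination. Setting out from 5, the sodium alkoxide (NaH, THF, 0 °C) is treated with (3E)-4-chloropent-3-en-2-one F4 (from pentane-2,4-dione and oxalyl chloride). Loss of chloride returns the vinylogous ester 7 with the thermodynamically preferred (E)-geometry.

**Further compounds**

F1 | step 5 | (4Z)-4-[(2R,3E)-2,5-dihydroxy-3-methylpent-3-en-1-ylidene]-3,5,5-trimethylcyclohex-2-en-1-one | CC1=CC(=O)CC(C)(C)/C1=C/[C@@H](O)/C(C)=C/CO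
F2 | step 5 | (1S,4Z)-4-[(2R,3E)-2,5-dihydroxy-3-methylpent-3-en-1-ylidene]-3,5,5-trimethylcyclohex-2-en-1-ol | CC1=C[C@@H](O)CC(C)(C)/C1=C/[C@@H](O)/C(C)=C/CO
F3 | step 5 | {(2R,6S,7S,7aS)-6-hydroxy-2-[(2E)-4-hydroxybut-2-en-2-yl]-4,4,7a-trimethyl-2,4,5,6,7,7a-hexahydro-1-benzofuran-7-yl}mercury trifluoroacetate | OC/C=C(\C)[C@H]1C=C2C(C)(C)C[C@H](O)[C@H]([Hg]OC(=O)C(F)(F)F)[C@@]2(C)O1
F0 | step 6 | none | none
F4 | step 4 | (3E)-4-chloropent-3-en-2-one | CC(=O)/C=C(\C)Cl
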